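The vessel, closed and stirred at constant temperature, does its visible moving early: in the teal and amber runs isomer of the product C falls during the first days, then stands within its scatter.

| flask | starting material | remark | time |
|---|---|---|---|
| teal | 0.025 M | run made earlier |  |
| amber | 0.038 M | run made earlier |  |
| flask | 0.050 M |  | 8.0 d |

| run | time / d | target / % | isomer of the product C / % |
|---|---|---|---|
| teal | 0.833 | 3.0 | 33.3 |
| teal | 1.25 | 2.3 | 30.5 |
| teal | 2.00 | 2.4 | 29.8 |
| teal | 4.00 | 2.2 | 29.3 |
| teal | 6.00 | 2.8 | 29.0 |
| teal | 10.0 | 1.7 | 28.6 |
| amber | 0.833 | 3.0 | 33.1 |
| amber | 1.25 | 2.3 | 30.7 |
| amber | 2.00 | 2.4 | 29.7 |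
| amber | 4.00 | 2.6 | 28.7 |
| amber | 6.00 | 1.9 | 29.0 |
| amber | 10.0 | 2.7 | 28.8 |

(scatter of a reading: 0.3 percentage points)

- what was read earlier has a scatter of 0.3 percentage points, one standard deviation
- what may be going on: isomer of the product B <-> starting material; target <-> isomer of the product A; starting material <-> dormant form; target <-> isomer of the product C; isomer of the product A <-> isomer of the product B; starting material <-> target

* target at 8.0 d, in percent of the starting material charged
* isomer of the product C at 8.0 d, in percent of the starting material charged

I fold the question into one number, reckoned from the teal readings of c(isomer of the product C), in percent of the charge.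

plateau, mean of the readings from 4.00 d on = 29.0%

relaxation time τ, from the excess over that plateau at 0.833 d and 1.25 d = 0.401 d

N = (time asked − first reading)/τ = 17.9

N, the number of relaxation times that the flask runs past the first reading, says how far the excess has died: far below the scatter. The amber run gives its own plateau 28.8%, τ 0.504 d and N 14.2, which leads the same way.

But N tells when, not where, and it can't see a slower movement. From 4.00 d to 10.0 d teal falls 0.7 percentage points while amber rises 0.1 points, so I see no shared drift. I commit to 28.9% isomer of the product C and, from the same late readings, 2.32% target.

The forecast, finding that “the percentages look concentration-independent”, gives 2.3% target and 28.8% isomer of the product C, the latter lower than mine.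

    isomer of the product B ⇌ starting material (k = 0.575 h⁻¹)
    target ⇌ isomer of the product A (K = 1.57, k = 0.203 h⁻¹)
    starting material ⇌ dormant form (K = 3.20, k = 0.155 h⁻¹)
    target ⇌ isomer of the product C (K = 11.9, k = 3.74 h⁻¹)
    isomer of the product A ⇌ isomer of the product B (K = 0.200, k = 0.520 h⁻¹)
    starting material ⇌ target (K = 0.160, k = 13.3 h⁻¹)

The flask gives 2.44% target and 29.0% isomer of the product C, within the forecast's margins. With the reaction of target to isomer of the product C struck out both ways, this flask gives 3.43% target instead. The neighbour flask read at 50 h has N = 3.12, for which my τ, read off the teal run, reckons an excess of 0.19 points, whereas that neighbour stands at 29.3% isomer of the product C, 0.30 points above this flask.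

(The readings were computed for an exercise; scatter was added.)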